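Target reaches the flask through intermediate A, so each yield is the share of substrate that takes that road and then has time to finish it.

| flask | substrate | reagent | capture agent | time | remark |
|---|---|---|---|---|---|
| cedar | 0.12 M | 2.00 equiv (fed, over 5.0 h) | 6.00 mM | 8.0 h | all else is in the flask from the start; the feed brings no volume worth counting |
| ash | 0.12 M (fed, over 5.0 h) | 2.00 equiv | 6.00 mM | 8.0 h | all else is in the flask from the start; the feed brings no volume worth counting |
| birch | 0.12 M | 2.00 equiv | 6.00 mM | 8.0 h | everything together at the start |
| maple | 0.12 M | 2.00 equiv (fed, over 30 min) | 6.00 mM | 8.0 h | all else is in the flask from the start; the feed brings no volume worth counting |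

    reagent + intermediate B → side product (k1 = 0.0192 M⁻¹ min⁻¹)
    reagent + intermediate B ⇌ intermediate C (K2 = 15 M⁻¹, k2 = 0.0450 M⁻¹ min⁻¹)
    substrate → intermediate A (k3 = 0.00831 min⁻¹)
    capture agent + intermediate C → trapped intermediate (k4 = 0.288 M⁻¹ min⁻¹)
    substrate + reagent → intermediate B (k5 = 0.105 M⁻¹ min⁻¹)
    intermediate A → target (k6 = 0.00772 min⁻¹)

* the flask that comes out highest in amount of target, in percent of the substrate charged, or "all alike" when all lie within 1.5 percentage points (cedar / ash / birch / maple / all alike)
* target at the end, in percent of the substrate charged, cedar
* target at the end, in percent of the substrate charged, ash
* target at the end, in percent of the substrate charged, birch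
* target at the end, in percent of the substrate charged, maple

- Substrate leaves alone for intermediate A, or with reagent for intermediate B, a pseudo-first-order loss at any given reagent level. Reckoned as 0.660, the lone rate constant over the reagent rate constant times the substrate charge, this is the balance level: the reagent, in fractions of the substrate charge, at which both routes run equally fast. The share going to intermediate A is the balance level over the balance level plus reagent.
- For the ceiling, take no reagent at all: the two first-order steps then put 89.6% into target by 8.0 h, and reagent can take substrate away but returns none.
- For a crude floor, hold reagent at its full 2.00 equiv: the share is 24.8%, which is where ash and birch begin.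
- In birch, if substrate is what consumes reagent, the share solves to about 29.5%.
- In cedar, reagent cannot exceed what has been fed, 0.400 h⁻¹ of the charge per hour. Summing hour-wide slices with that excess, and giving each slice's intermediate A its remaining time, I get a floor of 58.8% in target.
- The same count for maple sends at least 33.3% to intermediate A. Cedar's floor stands higher than the birch and maple figures, but the maple figure is itself a floor and ash has only its crude floor, so I lean to cedar without having proved its place.
- The forecast, holding that “the yield rises when reagent is kept low while substrate is present”, named cedar and gave 63% for cedar (58% to 67%), 29% for ash, 29.5% for birch and 36.5% for maple.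
- The simulation puts cedar highest, with 63.8% in cedar, 26.9% in ash, 29.5% in birch and 36.3% in maple, so cedar lies above my floor and below the ceiling.
- In cedar, half the making of intermediate A was done by 0.847 h while reagent was being fed, and half its conversion to target by 2.59 h. When the feed ended at 5.00 h, substrate stood at 0.554% and target at 54.6%. Target and intermediate A in cedar end at 66.9%, which against the balance level 0.660 reads as an effective reagent of 0.327 of the charge. The neighbour of cedar at 0.048 M substrate has a balance level of 1.65, its hour-slice floor comes to 70.6%, higher than the floor of cedar, and that flask holds 73.6% target.

(Its constants are those of an exercise, and the outcome is calculated.)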